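The runs come from a simulation on assumed constants; the scatter is artificial.

We decide to reckon in fractions of the charge: spring, dawn, noon and midnight each have 40 mM of D and run for 1.0 h, and they differ in their charge of L.

| setting | Wednesday's | Tuesday's | spring | dawn | noon | midnight |
|---|---|---|---|---|---|---|
| L | 0.35 M | 2.4 M | 0.40 M | 0.80 M | 1.5 M | 3.0 M |
| D | 40 mM | 40 mM | 40 mM | 40 mM | 40 mM | 40 mM |
| remark | run made earlier | run made earlier |  |  |  |  |
| time |  |  | 1.0 h | 1.0 h | 1.0 h | 1.0 h |

| run | time / min | X / % | L / % |
|---|---|---|---|
| Wednesday's | 5.00 | 57 | 47 |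
| Wednesday's | 10.0 | 79 | 23 |
| Wednesday's | 15.0 | 89 | 10 |
| Wednesday's | 20.0 | 94 | 6 |
| Wednesday's | 25.0 | 95 | 2 |
| Wednesday's | 30.0 | 100 | 2 |
| Tuesday's | 2.00 | 25 | 74 |
| Tuesday's | 6.00 | 59 | 42 |
| Tuesday's | 10.0 | 78 | 22 |
| Tuesday's | 15.0 | 88 | 9 |
| Tuesday's | 25.0 | 99 | 4 |
| Tuesday's | 30.0 | 100 | 2 |

(scatter of a reading: 1.5 percentage points)

1. [X] (only what is free in solution) at the end for spring, dawn, noon, midnight, in this order
2. the course of these numbers from the first flask to the last (falls all the way / rises all the way / hardly changes / falls, then rises / rises, then falls)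

- for X the E are counted in
- as a solid, counted per litre of solution: E
- steps under discussion: L + D -> J + X; L + J -> X + J; E <-> X
- the concentration of X that is asked is that of its free form alone
- "hardly changes" means that all values lie within two and a half points (for a concentration: within two and a half percent of the largest)

After 10.0 min, Wednesday's run has 23% of its L left and Tuesday's run 22%, though Tuesday's charge is 6.86 times Wednesday's. So L falls in a pseudo-first-order way, and Tuesday's readings give a rate constant of 0.152 min⁻¹. Dividing the X gained by the L lost between the same two readings removes time and gives 1.02: each L lost appears as one X, crystals counted in.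

Our own reckoning is 0.0112% for the end fraction, the share of the L charged still present at the end. The fraction read at 10.0 min did not move with the charge in the two runs, so we take our end fraction for spring, dawn, noon and midnight alike. The readings count E within X, so they do not show how X divides between solution and crystals.

The forecast gives 0.4 M, 0.8 M, 1.5 M and 3 M, so its course rises all the way: “With no evidence for a cap, my default is that everything stays free”.

The flasks give 0.00570 M, 0.00570 M, 0.00570 M and 0.00571 M of free X, so the course hardly changes.

    L + D → J + X (k = 0.0940 M⁻¹ s⁻¹)
    L + J → X + J, rate k2*[J]*[L] (k = 0.0610 M⁻¹ s⁻¹)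
    E ⇌ X, rate k3*(cs3 - [X]) while solid is left; crystals form when [X] > cs3 (solubility = 5.70 mM, k = 0.150 s⁻¹)

This free X matches the solubility in the last line above, 5.7 mM, and in the spring flask it is 1.43% of the charge, with E at 98.6%. Put on the midnight flask, our end fraction leaves 0.336 mM of L, less than the 0.00571 M of free X. There E stands at 99.8% after 1.00 h and at 99.8% after 10.0 h.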